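The vessel is closed and stirred, and a decision on it is due at 8.0 h.

| flask | starting material | coupling partner | second substrate | protic impurity | catalyst | temperature | remark | time |
|---|---|---|---|---|---|---|---|---|
| birch | 0.050 M | 0.10 M | 0.050 M | 0.015 M | 10 mM | 0 °C | the very flask that is asked about, followed so far |  |
| cedar | 0.050 M | 0.10 M | 0.034 M | 0.015 M | 10 mM | 0 °C | run made earlier |  |
| flask | 0.050 M | 0.100 M | 0.0500 M | 0.0150 M | 10 mM | 0 °C |  | 8.0 h |

- birch (time / min: target / %, starting material / %): 25.0: 48.8, 5.2; 40.0: 45.5, 1.4; 60.0: 43.9, 1.5; 120: 42.6, 0.8; 180: 44.4, 0; 300: 42.1, 0.6
- cedar (time / min: target / %, starting material / %): 4.00: 40.2, 37.9; 6.00: 48.1, 26.3; 12.0: 53.1, 10.4; 20.0: 51.6, 3.2; 30.0: 47.6, 0.4; 50.0: 44.4, 0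

(readings scatter by 1 percentage point)

- what is taken out of target is counted as made
- the numbers in the tables scatter by 1 percentage point (one standard deviation)
- what may be going on: target + catalyst <-> isomer of the product + catalyst; second substrate <-> dormant form; second substrate + coupling partner + catalyst -> catalyst + second product; starting material + coupling partner + catalyst -> catalyst + target; starting material + protic impurity -> quenched substrate
- the earlier runs do not show what temperature does; that part of a forecast is a guess
- additions bring no volume worth counting

- gamma: at 8.0 h add catalyst, 100% of the amount charged, then wait 15 h
- delta: at 8.0 h raise the temperature by 25 K, then wait 15 h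
- theta: at 8.0 h take out 90% of the target then present, then wait 15 h
- zeta: at 8.0 h add coupling partner, 50.0% of the amount charged, then wait 15 h
- epsilon: change nothing and wait 15 h more

- target, in percent of the starting material first charged, at 8.0 h
- what to do for the largest gain in target; "none" if nothing gains more than 2 percentage points (gamma / delta / theta / zeta / epsilon / none)
- target present, with what was taken out counted in, in percent of the starting material first charged, after theta
- target present, with what was taken out counted in, in percent of the starting material first charged, after zeta

Two chemists read these runs. The first calls the birch flask finished. Its starting material reads 0.8% at 120 min, and target scatters about 43.2% from 60.0 min to 300 min. So she answers none.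

The second calls it live. In the cedar run target fell from 53.1% at 12.0 min to 44.4% at 50.0 min, while starting material went from 10.4% to 0%. So something takes target as coupling fades, and the plateau of the birch flask shows that it stops well short of zero. He reads the flat stretch as an equilibrium of target and isomer under the catalyst (thermodynamic control). Pulling target out should then make more.

My own reckoning freezes what stands still. Once starting material is near zero, target plus isomer, the pool, stays fixed. The protic impurity can quench at most 30.0% of the starting material, one for one, so I take the pool at 70.0%. Plateau over pool gives 61.8%, the target share: the part of the pool standing as target at this temperature.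

Theta takes 38.9%. The isomer refills the part of that outside the share, so the gain is 15 percentage points and theta totals 58.1%. Zeta and gamma leave the share as it is. No earlier run shows another temperature.

The forecast is the second chemist's number: 43.2% now, 58.5% after theta, 43.2% after zeta, best theta. Its pool stands at about 72 percent against my 70.0%, and of warming it says “Heating is a guess”.

    target + catalyst ⇌ isomer of the product + catalyst, rate k1*[catalyst]*[target] forward; the back reaction follows from the equilibrium constant (K = 0.730, k = 2.80 M⁻¹ min⁻¹, Ea = 53.0 kJ mol⁻¹, ΔH = −74.0 kJ mol⁻¹)
    second substrate ⇌ dormant form (K = 4.00, k = 0.0730 min⁻¹, Ea = 89.0 kJ mol⁻¹, ΔH = 11.0 kJ mol⁻¹)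
    second substrate + coupling partner + catalyst → catalyst + second product (k = 280 M⁻² min⁻¹, Ea = 44.0 kJ mol⁻¹)
    starting material + coupling partner + catalyst → catalyst + target (k = 240 M⁻² min⁻¹, Ea = 35.0 kJ mol⁻¹)
    starting material + protic impurity → quenched substrate (k = 8.00 M⁻¹ min⁻¹, Ea = 43.0 kJ mol⁻¹)
    (constants at 0 °C)

The flask gave 42.2% at 8.0 h, 58.2% after theta and 42.2% after zeta, but the best was delta, gaining 28 points against 16 points for theta. Coupling and quench ran while starting material stood, the coupling reaching the midpoint of its turnover by 2.85 min; the exchange of target with isomer ran behind it, midpoint 16.5 min. The finished view held for gamma, zeta and epsilon: 0 points, 0 points, 0 points. With 0.0060 M of protic impurity, the share 61.8% of a pool of 88.0% gives 54.4%, and that neighbour flask stood at 51.1%.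

The readings stem from a simulated flask on assumed constants.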